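**Retrosynthetic overview**
- The target is a 1-aryl-2,3-bis(hydroxymethyl)tetralin with a 1,2-trans, 2,3-trans arrangement (1R,2S,3S). The C1–aryl bond comes from an SN1 Friedel–Crafts reaction of syringol (2,6-dimethoxyphenol) on the C1 benzylic cation of a 2,3-trans-disubstituted 1-tetralol. The cation is attacked anti to the C2 substituent.
- The tetralin ring, with its trans C2/C3 stereocenters, is built in one step. An iminium-catalysed photoenolization/Diels–Alder reaction joins an o-methylbenzaldehyde to ethyl 4-oxobut-2-enoate.
- The two future CH2OH carbons are the aldehyde and ester carbons of the dienophile. Either cycloaddition regiochemistry therefore converges on the same bis(hydroxymethyl) constitution after reduction.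
- The aldehyde comes from creosol by O-benzylation and formylation para to the OMe group.
- Ring order: the tetralin ring forms first (Step 3), and the pendant aryl ring is attached last (Step 4).

Assumption: the (S)-catalyst 5 delivers the (2S,3S) series required by the target. If the opposite enantiomer is obtained, the (R)-catalyst is used. Tetralin numbering below follows the target, with C1 bearing the aryl group.

---

**Step 1**
Reactants: 1 (creosol, 2-methoxy-4-methylphenol)
Product: 2 (4-(benzyloxy)-3-methoxytoluene)
Conditions: BnBr, K2CO3, DMF, 25 °C
Reagents that add atoms: benzyl bromide, BrCc1ccccc1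
Why: Williamson O-benzylation protects the future C7 phenol. The benzyl group survives the photochemistry, the acid and LiAlH4, and is removed at the end.

**Step 2**
Reactants: 2
Product: 3 (5-(benzyloxy)-4-methoxy-2-methylbenzaldehyde)
Conditions: Cl2CHOMe, SnCl4, CH2Cl2, 0 °C; aqueous workup
Reagents that add atoms: dichloromethyl methyl ether, ClC(Cl)OC; water, O
Why: Rieche formylation goes at the position para to the OMe group and ortho to the methyl. This is the most activated unhindered site, and it sets the CHO/CH3 pair needed for photoenolization.

**Step 3**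
Reactants: 3; 4 (ethyl (E)-4-oxobut-2-enoate); 5 ((S)-diarylprolinol TMS ether catalyst)
Product: 6 (ethyl (2S,3S)-7-(benzyloxy)-1-hydroxy-2-(hydroxymethyl)-6-methoxy-1,2,3,4-tetrahydronaphthalene-3-carboxylate, with the tetralin numbered from the carbinol carbon as C1; C1 epimeric)
Conditions: 5 (20 mol%), 2-nitrobenzoic acid (20 mol%), CH2Cl2, 365 nm LEDs, –10 °C, 24 h; then NaBH4, MeOH, –20 °C, one pot
Reagents that add atoms: none (NaBH4 adds only hydrogen)
Why: Proposed new method: irradiation of 3 gives the triplet aldehyde, which undergoes 1,5-H transfer from the o-methyl group to give the (Z)-hydroxy-o-quinodimethane. The iminium ion of enal 4 traps this diene, and the bulky catalyst shields one face, which sets C2 and C3. The concerted, suprafacial [4+2] keeps the E geometry of the enal, so C2 and C3 end up trans. The nucleophilic CH2 terminus of the 1-oxygenated diene bonds to the iminium β-carbon, which carries the ester. The CHO group therefore ends up at C2, next to the carbinol carbon. In situ NaBH4 reduction of that CHO group prevents retro-aldol, epimerization and dehydration of the β-hydroxy aldehyde. The closest known reaction types are iminium-catalysed Diels–Alder trapping of photogenerated hydroxy-o-quinodimethanes with enals, and photoenol Diels–Alder reactions in natural-product synthesis. What is new is the electron-rich 4,5-dialkoxy-2-methylbenzaldehyde combined with a fumaraldehyde-type 1,4-dicarbonyl enal. This delivers both lignan hydroxymethyl carbons and the trans C2/C3 stereocenters in one step.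

**Step 4**
Reactants: 6; 7 (syringol, 2,6-dimethoxyphenol)
Product: 8 (ethyl (1R,2S,3S)-7-(benzyloxy)-1-(4-hydroxy-3,5-dimethoxyphenyl)-2-(hydroxymethyl)-6-methoxy-1,2,3,4-tetrahydronaphthalene-3-carboxylate; it may partly lactonize to the trans-fused γ-lactone)
Conditions: 7 (4 equiv), p-TsOH·H2O (10 mol%), HFIP, 25 °C
Reagents that add atoms: none (syringol is reactant 7)
Why: The C1–OH is para to the C6 methoxy group through C8a and ionizes readily in HFIP. Syringol attacks through its free para carbon in an SN1 Friedel–Crafts benzylation, and the phenol OH stays unprotected. The cation is attacked anti to the C2–CH2OH group, giving the 1,2-trans, 2,3-trans arrangement. The C1 configuration of 6 is erased, so its epimers converge. The C2–CH2OH cannot trap the cation intramolecularly, because that would form a strained oxetane.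

**Step 5**
Reactants: 8
Product: 9 ((1R,2S,3S)-7-(benzyloxy)-1-(4-hydroxy-3,5-dimethoxyphenyl)-6-methoxy-2,3-bis(hydroxymethyl)-1,2,3,4-tetrahydronaphthalene)
Conditions: LiAlH4 (4 equiv), THF, 0 °C to 25 °C
Reagents that add atoms: none (LiAlH4 adds only hydrogen)
Why: Hydride reduction of the ester (or lactone) to the primary alcohol leaves the three stereocenters untouched, because the new CH2OH groups are not epimerizable. The free phenol, the benzyl ether and the aryl methyl ethers survive.

**Step 6**
Reactants: 9
Product: 10 (target, (1R,2S,3S)-7-hydroxy-1-(4-hydroxy-3,5-dimethoxyphenyl)-6-methoxy-2,3-bis(hydroxymethyl)-1,2,3,4-tetrahydronaphthalene)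
Conditions: H2 (1 atm), 10% Pd/C, EtOAc/EtOH, 25 °C
Reagents that add atoms: none (H2 adds only hydrogen)
Why: Hydrogenolysis removes the O-benzyl group to release the C7 phenol. The diarylmethine carbon, the aryl methyl ethers and the stereocenters are unaffected.

---

**Compound list**

| No. | Name | SMILES | Role |
|---|---|---|---|
| 1 | Creosol (2-methoxy-4-methylphenol) | COc1cc(C)ccc1O | starting material |
| 2 | 4-(Benzyloxy)-3-methoxytoluene | COc1cc(C)ccc1OCc1ccccc1 | intermediate |
| 3 | 5-(Benzyloxy)-4-methoxy-2-methylbenzaldehyde | O=Cc1cc(OCc2ccccc2)c(OC)cc1C | intermediate |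
| 4 | Ethyl (E)-4-oxobut-2-enoate | CCOC(=O)/C=C/C=O | starting material |
| 5 | (S)-α,α-Bis[3,5-bis(trifluoromethyl)phenyl]prolinol TMS ether (chiral amine catalyst, not incorporated into the product) | C[Si](C)(C)OC(c1cc(C(F)(F)F)cc(C(F)(F)F)c1)(c1cc(C(F)(F)F)cc(C(F)(F)F)c1)[C@@H]1CCCN1 | starting material |
| 6 | Ethyl (2S,3S)-7-(benzyloxy)-1-hydroxy-2-(hydroxymethyl)-6-methoxy-1,2,3,4-tetrahydronaphthalene-3-carboxylate (C1 epimeric) | COc1cc2c(cc1OCc1ccccc1)C(O)[C@H](CO)[C@@H](C(=O)OCC)C2 | intermediate |
| 7 | 2,6-Dimethoxyphenol (syringol) | COc1cccc(OC)c1O | starting material |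
| 8 | Ethyl (1R,2S,3S)-7-(benzyloxy)-1-(4-hydroxy-3,5-dimethoxyphenyl)-2-(hydroxymethyl)-6-methoxy-1,2,3,4-tetrahydronaphthalene-3-carboxylate | COc1cc2c(cc1OCc1ccccc1)[C@@H](c1cc(OC)c(O)c(OC)c1)[C@H](CO)[C@@H](C(=O)OCC)C2 | intermediate |
| 9 | (1R,2S,3S)-7-(Benzyloxy)-1-(4-hydroxy-3,5-dimethoxyphenyl)-6-methoxy-2,3-bis(hydroxymethyl)-1,2,3,4-tetrahydronaphthalene | COc1cc2c(cc1OCc1ccccc1)[C@@H](c1cc(OC)c(O)c(OC)c1)[C@H](CO)[C@@H](CO)C2 | intermediate |
| 10 | (1R,2S,3S)-7-Hydroxy-1-(4-hydroxy-3,5-dimethoxyphenyl)-6-methoxy-2,3-bis(hydroxymethyl)-1,2,3,4-tetrahydronaphthalene | COc1cc2c(cc1O)[C@@H](c1cc(OC)c(O)c(OC)c1)[C@H](CO)[C@@H](CO)C2 | target |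

**Total step count:** 6. **Longest linear sequence:** 6 steps (1 → 2 → 3 → 6 → 8 → 9 → 10).

**Three steps most likely to fail**
1. **Step 3 (proposed new photo-organocatalytic Diels–Alder).**
   - Risks: amine quenching of the triplet aldehyde, low photoenolization efficiency of the electron-rich aldehyde, and modest ee.
   - Fallback: run the known racemic photoenol Diels–Alder of 3 with dimethyl fumarate (no catalyst), giving the 2,3-trans diester. Carry the racemate through SN1 arylation, LiAlH4 reduction (which reduces both esters) and hydrogenolysis. Resolve by preparative chiral HPLC at the triol stage.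
2. **Step 4 (C1 diastereoselectivity, and benzyl cleavage or transfer to syringol under acid).**
   - Fallback: form the C1–aryl bond by intramolecular cationic cyclisation instead. Start from the enantioenriched 2,3-trans-dibenzylbutane-1,4-diol bearing a 4-hydroxy-3-methoxybenzyl and a 4-hydroxy-3,5-dimethoxybenzyl group. It is made from a trans-dibenzylbutyrolactone by an Evans-auxiliary alkylation sequence and LiAlH4 reduction. Oxidise the syringyl benzylic CH2 with DDQ to the p-quinone methide, then cyclise with acid onto the guaiacyl ring para to its OMe group. This is the known biomimetic secoisolariciresinol-to-isolariciresinol cyclisation, and it gives the 1,2-trans aryltetralin.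
3. **Step 2 (regioselective formylation without debenzylation).**
   - Fallback: start from commercial 2-bromo-5-hydroxy-4-methoxybenzaldehyde (the isovanillin bromination product). O-benzylate it, then install the methyl group by Suzuki coupling with methylboronic acid or trimethylboroxine to give 3 with guaranteed regiochemistry.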